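Rings B and C are each an O1–C2–C3–C4 dihydropyran fused to a tropolone (rings A and D). Cutting O1–C2 and C3–C4 in both leaves two copies of one tropolone o-quinone methide and all-E nona-1,3,5,7-tetraene, whose vinyl end becomes C2/C3 of ring C and whose E-propenyl end becomes C2/C3 (with the C3 methyl) of ring B. The key step is this twofold inverse-demand hetero-Diels–Alder reaction under a chiral Brønsted acid: four bonds, two rings and three stereocentres form at once. Its precursors are the tetraene and free 2,4-dihydroxy-5-(hydroxymethyl)-6-methyltropone, whose C4–OH/CH2OH pair releases the o-quinone methide and whose C2–OH gives the acid a second anchor.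

Key step: step 8

Assumption: the sense of induction of the chiral acid cannot be predicted; the (R)-acid is written, and the (S)-acid is used instead if it proves to give the (2S,3S,2′S) series.

Step 1
Reactants: 1 (2E,4E)-hexa-2,4-dienal (sorbaldehyde); 2 diethyl allylphosphonate
Product: 5 (3E,5E,7E)-nona-1,3,5,7-tetraene, via lithiated phosphonate 3 (not isolated), via lithium oxidophosphonate 4 (not isolated)
Conditions: 2, n-BuLi, THF, −78 °C; DMPU; then 1, −78 °C → rt; kept as a pentane solution with BHT under argon
Reagents that add atoms: none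
Why: Horner–Wadsworth–Emmons olefination: the lithiated allylic phosphonate adds through its α-carbon to the aldehyde, and syn-elimination of lithium diethyl phosphate, favoured by the polar additive, should give the new C3=C4 bond E-selectively while the E,E-diene of 1 is untouched.

Step 2
Reactants: 6 ethoxyacetylene
Product: 8 methyl 3-ethoxyprop-2-ynoate, via lithium ethoxyacetylide 7 (not isolated)
Conditions: n-BuLi, THF, −78 °C; then inverse addition to ClCO2Me, THF, −78 °C
Reagents that add atoms: methyl chloroformate, COC(=O)Cl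
Why: C-acylation of a lithium acetylide by a chloroformate (inverse addition keeps the chloroformate in excess and prevents a second addition) should give the push–pull ynol ether ester.

Step 3
Reactants: 9 allomaltol (5-hydroxy-2-methyl-4H-pyran-4-one)
Product: 10 5-hydroxy-4-methoxy-2-methylpyrylium trifluoromethanesulfonate
Conditions: MeOTf, CH2Cl2, reflux
Reagents that add atoms: methyl triflate, COS(=O)(=O)C(F)(F)F
Why: O-alkylation of the 4-pyranone carbonyl, its most nucleophilic site, by the hard methylating agent should give the aromatic hydroxypyrylium salt.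

Step 4
Reactants: 10 5-hydroxy-4-methoxy-2-methylpyrylium trifluoromethanesulfonate; 8 methyl 3-ethoxyprop-2-ynoate
Product: 12 methyl 7-ethoxy-3-methoxy-5-methyl-2-oxo-8-oxabicyclo[3.2.1]octa-3,6-diene-6-carboxylate (racemic), via oxidopyrylium ylide 11 (not isolated)
Conditions: PhNMe2 (1.2 equiv), 8 (3 equiv), CH2Cl2, sealed tube, 60 °C
Reagents that add atoms: none
Why: Oxidopyrylium [5+2] cycloaddition: deprotonation gives ylide 11, whose unsubstituted carbon next to the oxido group (nucleophilic) should bond to the ethoxy-bearing alkyne carbon (electrophilic) and whose methyl-bearing carbon to the ester-bearing carbon, the orientation expected for alkynoates, so that OEt sits at C7 and CO2Me at C6; both stereocentres of racemic 12 are lost in step 5.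

Step 5
Reactants: 12 methyl 7-ethoxy-3-methoxy-5-methyl-2-oxo-8-oxabicyclo[3.2.1]octa-3,6-diene-6-carboxylate
Product: 14 methyl 7-ethoxy-4-methoxy-2-methyl-5-oxocyclohepta-1,3,6-triene-1-carboxylate, via hydroxy ketone 13 (not isolated)
Conditions: SmI2 (2.2 equiv), THF/MeOH, −78 °C; then 1 M HCl, −78 °C → rt
Reagents that add atoms: none
Why: Reductive cleavage of an α-alkoxy ketone by SmI2 (ketyl formation, scission of the C1–O8 bond next to C2=O) followed by acid dehydration of the tertiary C5 carbinol, driven by aromatisation, should remove the bridging oxygen and give the 2-methoxytropone; the alkoxy-substituted C6=C7 bond (a vinylogous carbonate) should resist SmI2.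

Step 6
Reactants: 14 methyl 7-ethoxy-4-methoxy-2-methyl-5-oxocyclohepta-1,3,6-triene-1-carboxylate
Product: 15 methyl 2,4-dihydroxy-7-methyl-5-oxocyclohepta-1,3,6-triene-1-carboxylate
Conditions: BBr3 (3 equiv), CH2Cl2, −78 → 0 °C; aqueous work-up
Reagents that add atoms: none
Why: Lewis acid ether cleavage: boron binds the ring carbonyl and ester carbonyl oxygens and bromide dealkylates the two vinylogous ester ethers (SN2 at methyl and at ethyl), while the methyl ester should survive at low temperature.

Step 7
Reactants: 15 methyl 2,4-dihydroxy-7-methyl-5-oxocyclohepta-1,3,6-triene-1-carboxylate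
Product: 17 2,4-dihydroxy-5-(hydroxymethyl)-6-methylcyclohepta-2,4,6-trien-1-one, via aldehyde 16 (not isolated)
Conditions: LiAlH4 (4 equiv), THF, 0 °C → rt; Rochelle salt, pH 5 buffer
Reagents that add atoms: none
Why: Hydride reduction of a salicylate-type ester: the acidic hydroxyls are deprotonated first and the resulting aluminium tropolonate should be inert to hydride, so only the ester is reduced, via aldehyde 16, to the carbinol; the temperature is kept low to avoid hydrogenolysis through an o-quinone methide.

Step 8
Reactants: 17 2,4-dihydroxy-5-(hydroxymethyl)-6-methylcyclohepta-2,4,6-trien-1-one (2.4 equiv); 5 (3E,5E,7E)-nona-1,3,5,7-tetraene (1 equiv)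
Product: 20 (2R,3R)-8-hydroxy-2-{(1E,3E)-4-[(2R)-8-hydroxy-5-methyl-7-oxo-2,3,4,7-tetrahydrocyclohepta[b]pyran-2-yl]buta-1,3-dien-1-yl}-3,5-dimethyl-3,4-dihydrocyclohepta[b]pyran-7(2H)-one, via o-quinone methide 18 (not isolated), via heptatrienyl monoadduct 19 (not isolated)
Conditions: (R)-[3,3′-bis(2,4,6-triisopropylphenyl)-BINOL]P(=O)NHTf (10 mol%), 5 Å MS, CH2Cl2, −20 °C → rt, dark; SiO2 chromatography, then HPLC
Reagents that add atoms: none
Why: Proposed new method: the acid ionises the carbinol of 17 (loss of water, taken up by the sieves) and stays hydrogen-bonded to C4=O and the free C2–OH of o-quinone methide 18, whose exocyclic CH2 bonds to the terminal carbon of a polyene end while the C4 oxygen closes on the neighbouring carbon in a concerted, asynchronous inverse-demand [4+2], first at C1/C2 of 5 (giving 19) and then at C8/C7. The closest known reaction types are the thermal hetero-Diels–Alder reaction of tropolone o-quinone methides with alkenes and the chiral Brønsted acid catalysed [4+2] of benzenoid o-quinone methides, made from o-hydroxybenzyl alcohols, with styrenes; the twofold, catalyst-controlled use on a tropolone and a bare polyene is the untested part. Rings B and C each close in cycloaddition mode (in the stepwise limit, 6-endo capture of an allylic cation by the C4 oxygen). The trans C2/C3 pair of ring B follows from suprafacial addition to the E-propenyl end, and the absolute configuration at C2 and C3 of ring B and at C2 of ring C is set by the acid, which should block one face of each alkene terminus, the two events being independent. The step needs terminal regio- and site-selectivity, secured by the polyene HOMO (largest coefficients at C1 and C8) and by allylic stabilisation of charge at C2 and C7, and it needs the second o-quinone methide to take the far end, secured by the hindered, inductively deactivated alkene next to the new ether carbon.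

Compound list
1 | (2E,4E)-hexa-2,4-dienal (sorbaldehyde) | C/C=C/C=C/C=O | starting material
2 | diethyl allylphosphonate | C=CCP(=O)(OCC)OCC | starting material
3 | α-lithiated diethyl allylphosphonate (not isolated) | [Li+].C=C[CH-]P(=O)(OCC)OCC | intermediate
4 | lithium (5E,7E)-3-(diethoxyphosphoryl)nona-1,5,7-trien-4-olate (not isolated, diastereomer mixture) | [Li+].C/C=C/C=C/C([O-])C(C=C)P(=O)(OCC)OCC | intermediate
5 | (3E,5E,7E)-nona-1,3,5,7-tetraene | C=C/C=C/C=C/C=C/C | intermediate
6 | ethoxyacetylene | C#COCC | starting material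
7 | lithium ethoxyacetylide (not isolated) | [Li+].[C-]#COCC | intermediate
8 | methyl 3-ethoxyprop-2-ynoate | CCOC#CC(=O)OC | intermediate
9 | allomaltol (5-hydroxy-2-methyl-4H-pyran-4-one) | Cc1cc(=O)c(O)co1 | starting material
10 | 5-hydroxy-4-methoxy-2-methylpyrylium trifluoromethanesulfonate | Cc1cc(OC)c(O)c[o+]1.[O-]S(=O)(=O)C(F)(F)F | intermediate
11 | 4-methoxy-6-methylpyrylium-3-olate (oxidopyrylium ylide, not isolated) | Cc1cc(OC)c([O-])c[o+]1 | intermediate
12 | methyl 7-ethoxy-3-methoxy-5-methyl-2-oxo-8-oxabicyclo[3.2.1]octa-3,6-diene-6-carboxylate (racemic) | COC(=O)C1=C(OCC)C2OC1(C)C=C(OC)C2=O | intermediate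
13 | methyl 2-ethoxy-7-hydroxy-5-methoxy-7-methyl-4-oxocyclohepta-1,5-diene-1-carboxylate (racemic, not isolated) | CCOC1=C(C(=O)OC)C(C)(O)C=C(OC)C(=O)C1 | intermediate
14 | methyl 7-ethoxy-4-methoxy-2-methyl-5-oxocyclohepta-1,3,6-triene-1-carboxylate | CCOc1cc(=O)c(OC)cc(C)c1C(=O)OC | intermediate
15 | methyl 2,4-dihydroxy-7-methyl-5-oxocyclohepta-1,3,6-triene-1-carboxylate (tropolone tautomers interconvert) | Cc1cc(=O)c(O)cc(O)c1C(=O)OC | intermediate
16 | 2,4-dihydroxy-7-methyl-5-oxocyclohepta-1,3,6-triene-1-carbaldehyde (not isolated) | Cc1cc(=O)c(O)cc(O)c1C=O | intermediate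
17 | 2,4-dihydroxy-5-(hydroxymethyl)-6-methylcyclohepta-2,4,6-trien-1-one | Cc1cc(=O)c(O)cc(O)c1CO | intermediate
18 | 2-hydroxy-6-methyl-5-methylidenecyclohepta-2,6-diene-1,4-dione (tropolone o-quinone methide, not isolated) | C=C1C(C)=CC(=O)C(O)=CC1=O | intermediate
19 | (2R)-2-[(1E,3E,5E)-hepta-1,3,5-trien-1-yl]-8-hydroxy-5-methyl-3,4-dihydrocyclohepta[b]pyran-7(2H)-one (not isolated) | C/C=C/C=C/C=C/[C@H]1CCc2c(C)cc(=O)c(O)cc2O1 | intermediate
20 | (2R,3R)-8-hydroxy-2-{(1E,3E)-4-[(2R)-8-hydroxy-5-methyl-7-oxo-2,3,4,7-tetrahydrocyclohepta[b]pyran-2-yl]buta-1,3-dien-1-yl}-3,5-dimethyl-3,4-dihydrocyclohepta[b]pyran-7(2H)-one | Cc1cc(=O)c(O)cc2c1C[C@@H](C)[C@H](/C=C/C=C/[C@H]1CCc3c(C)cc(=O)c(O)cc3O1)O2 | target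

Total steps: 8. Longest linear sequence: 6 steps (9 → 10 → 12 → 14 → 15 → 17 → 20).

Steps most likely to fail

Step 8. The acid may discriminate the alkene faces too weakly, so that the two ends add without a common absolute sense. It may also ionise the allylic C2–O bonds of the products (epimerisation), or the o-quinone methide may condense with itself faster than it meets the polyene. The fallback sets out from 17 and 5 and returns at 20, using only the known thermal reaction. 17 (2.4 equiv) and 5 are heated without catalyst in p-xylene at 140–150 °C in a sealed tube, so that 18 forms by thermal dehydration and adds twice. This should give 20 together with the (2S,3S,2′S)-enantiomer F1, the (2R,3R,2′S)-diastereomer F2 and the (2S,3S,2′R)-diastereomer F3. The pair 20/F1 is separated from F2/F3 by HPLC on silica, and 20 from F1 by preparative HPLC on a chiral stationary phase.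

Step 4. The ynol ether ester 8 may decompose (retro-ene loss of ethylene, hydration by the acidic salt) or the ylide may dimerise before cycloaddition takes place. The fallback sets out from 10 and returns at 12. 10 is combined with commercial methyl 3-bromopropiolate, a robust electron-poor alkyne (PhNMe2, CH2Cl2, 60 °C), to give methyl 7-bromo-3-methoxy-5-methyl-2-oxo-8-oxabicyclo[3.2.1]octa-3,6-diene-6-carboxylate F4. Addition–elimination with NaOEt in EtOH at −20 °C then exchanges bromide for ethoxide at C7.

Step 7. The oxido-conjugated ester may resist hydride, or the new carbinol may be over-reduced by hydrogenolysis through an aluminium-bound o-quinone methide. The fallback sets out from 15 and returns at 17. 15 is saponified (LiOH, THF/H2O, rt) to 2,4-dihydroxy-7-methyl-5-oxocyclohepta-1,3,6-triene-1-carboxylic acid F5. The acid is then reduced chemoselectively with BH3·SMe2 in THF (0 °C → rt, methanol quench to break the borate chelates).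

Further compounds
F1 | step 8 | (2S,3S)-8-hydroxy-2-{(1E,3E)-4-[(2S)-8-hydroxy-5-methyl-7-oxo-2,3,4,7-tetrahydrocyclohepta[b]pyran-2-yl]buta-1,3-dien-1-yl}-3,5-dimethyl-3,4-dihydrocyclohepta[b]pyran-7(2H)-one | Cc1cc(=O)c(O)cc2c1C[C@H](C)[C@@H](/C=C/C=C/[C@@H]1CCc3c(C)cc(=O)c(O)cc3O1)O2
F2 | step 8 | (2R,3R)-8-hydroxy-2-{(1E,3E)-4-[(2S)-8-hydroxy-5-methyl-7-oxo-2,3,4,7-tetrahydrocyclohepta[b]pyran-2-yl]buta-1,3-dien-1-yl}-3,5-dimethyl-3,4-dihydrocyclohepta[b]pyran-7(2H)-one | Cc1cc(=O)c(O)cc2c1C[C@@H](C)[C@H](/C=C/C=C/[C@@H]1CCc3c(C)cc(=O)c(O)cc3O1)O2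
F3 | step 8 | (2S,3S)-8-hydroxy-2-{(1E,3E)-4-[(2R)-8-hydroxy-5-methyl-7-oxo-2,3,4,7-tetrahydrocyclohepta[b]pyran-2-yl]buta-1,3-dien-1-yl}-3,5-dimethyl-3,4-dihydrocyclohepta[b]pyran-7(2H)-one | Cc1cc(=O)c(O)cc2c1C[C@H](C)[C@@H](/C=C/C=C/[C@H]1CCc3c(C)cc(=O)c(O)cc3O1)O2
F4 | step 4 | methyl 7-bromo-3-methoxy-5-methyl-2-oxo-8-oxabicyclo[3.2.1]octa-3,6-diene-6-carboxylate (racemic) | COC(=O)C1=C(Br)C2OC1(C)C=C(OC)C2=O
F5 | step 7 | 2,4-dihydroxy-7-methyl-5-oxocyclohepta-1,3,6-triene-1-carboxylic acid | Cc1cc(=O)c(O)cc(O)c1C(=O)O
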